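**Plan**
- Retrosynthetic cuts in the upper part, in order: the acetate, ring D at O–C15, ring C at O–C13, then C14–C15, C11–C12 and C9=C11. What remains is an 8α-methyl 11-nordrimane-6,9-dione (labdane numbering; rings A and B decalin, C oxolane, D dihydrofuran).
- Enabling feature: in ring B the only two heteroatom-bearing carbons, C6 and C9, stand 1,4 to each other. C9 can therefore be the oxygenated inner carbon of a C7=C8–C9=C10 diene, and C6 the acceptor-bearing carbon of a C5=C6 dienophile. C1–C4 of ring A already tie C10 to C5, so cutting C5–C10 and C6–C7 opens rings A and B together to an achiral nitro triene.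
- The triene is cut at C5–C6 (Henry reaction) and at C1–C2 (terminal alkylation of a 3-silyloxypentadienyl anion, which fixes the enol ether geometry).
- Forward order: two short branches are joined to the chain, rings A and B form together by an intramolecular [4+2], then ring C closes by epoxide opening, ring D by alkynol cycloisomerisation, and the acetate goes on last.
- Stereochemistry: C5, C6 and C10 come from the cycloaddition (relative sense from the Z enol ether, the E nitroalkene and the nitro-endo chair; absolute sense from a chiral bis-thiourea). C8 is set by equilibration, 6β-O by α-face hydride delivery, C9 by α-face epoxidation, and C13 by Sharpless epoxidation followed by inversion.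

Key step: step 9

Assumption: no model predicts the sense of induction of the bis-thiourea in step 9. The enantiomer of the catalyst that gives 17 is taken, as judged from the first run.

Step 1
Reactants: 1 methyl isobutyrate; 2 1,2-dibromoethane
Product: 4 methyl 4-bromo-2,2-dimethylbutanoate, via lithium enolate 3 (not isolated)
Conditions: LiN(i-Pr)2, THF, −78 °C; then 2 (3 equiv), −78 °C to rt
Reagents that add atoms: none
Why: SN2 alkylation of a fully substituted ester enolate by a primary dihalide used in excess; the product has no α-hydrogen, so neither a second alkylation at that carbon nor ring closure can follow.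

Step 2
Reactants: 4 methyl 4-bromo-2,2-dimethylbutanoate
Product: 5 methyl 4-iodo-2,2-dimethylbutanoate
Conditions: NaI, acetone, reflux
Reagents that add atoms: sodium iodide, [Na+].[I-]
Why: Finkelstein exchange, driven by precipitation of NaBr, gives the iodide, whose fast substitution at low temperature is needed in step 5.

Step 3
Reactants: 6 methacrolein; 7 isopropenylmagnesium bromide, CH2=C(CH3)MgBr
Product: 8 2,4-dimethylpenta-1,4-dien-3-ol
Conditions: THF, −78 to 0 °C; aqueous work-up
Reagents that add atoms: none
Why: 1,2-addition of a vinylic Grignard reagent to an enal; the carbinol carbon carries two identical isopropenyl groups, so no stereocentre arises.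

Step 4
Reactants: 8 2,4-dimethylpenta-1,4-dien-3-ol
Product: 9 tert-butyl[(2,4-dimethylpenta-1,4-dien-3-yl)oxy]dimethylsilane
Conditions: t-BuMe2SiCl, imidazole, DMF, rt
Reagents that add atoms: tert-butyldimethylsilyl chloride, CC(C)(C)[Si](C)(C)Cl
Why: Standard imidazole-promoted silylation of a secondary alcohol; the bulky silyl group is chosen because it resists O-to-C migration in the anion of step 5 and survives steps 6 to 9.

Step 5
Reactants: 9 tert-butyl[(2,4-dimethylpenta-1,4-dien-3-yl)oxy]dimethylsilane; 5 methyl 4-iodo-2,2-dimethylbutanoate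
Product: 11 methyl (6Z)-7-(tert-butyldimethylsilyloxy)-2,2,6,8-tetramethylnona-6,8-dienoate, via silyloxypentadienyllithium 10 (not isolated)
Conditions: s-BuLi, THF, −78 °C; then 5, −78 to −30 °C; chromatography on Et3N-deactivated silica
Reagents that add atoms: none
Why: Removal of the doubly allylic, oxygen-bearing hydrogen gives a 3-silyloxypentadienyllithium, a class of anion that primary halides alkylate at the terminus (C1–C2 bond); internal O···Li coordination holds the reacting terminus cis to oxygen, so the chain should end up cis to OSi (Z enol ether, tether outside the diene), and the hindered ester without α-hydrogen should be spared at this temperature.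

Step 6
Reactants: 11 methyl (6Z)-7-(tert-butyldimethylsilyloxy)-2,2,6,8-tetramethylnona-6,8-dienoate
Product: 12 (6Z)-7-(tert-butyldimethylsilyloxy)-2,2,6,8-tetramethylnona-6,8-dienal
Conditions: i-Bu2AlH (1.1 equiv), CH2Cl2, −78 °C; aq. KNaC4H4O6 work-up
Reagents that add atoms: none
Why: Partial ester reduction; the neopentyl-type aluminium hemiacetal is stable at −78 °C and collapses to the aldehyde only on the neutral tartrate work-up, which leaves the enol ether intact.

Step 7
Reactants: 12 (6Z)-7-(tert-butyldimethylsilyloxy)-2,2,6,8-tetramethylnona-6,8-dienal; 13 nitromethane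
Product: 14 (7Z)-8-(tert-butyldimethylsilyloxy)-3,3,7,9-tetramethyl-1-nitrodeca-7,9-dien-2-ol (racemic)
Conditions: 13 (10 equiv), KOt-Bu (10 mol %), THF/t-BuOH, 0 °C
Reagents that add atoms: none
Why: Henry reaction forming C5–C6; the non-enolisable aldehyde can only accept the nitronate, excess nitromethane buffers the catalytic base, and the new carbinol centre is erased in step 8.

Step 8
Reactants: 14 (7Z)-8-(tert-butyldimethylsilyloxy)-3,3,7,9-tetramethyl-1-nitrodeca-7,9-dien-2-ol
Product: 16 (1E,7Z)-8-(tert-butyldimethylsilyloxy)-3,3,7,9-tetramethyl-1-nitrodeca-1,7,9-triene, via nitro mesylate 15 (not isolated)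
Conditions: MeSO2Cl, Et3N, CH2Cl2, −20 to 0 °C
Reagents that add atoms: none
Why: Mesylation followed by E1cB elimination of the β-nitro mesylate; the quaternary C4 forces the E nitroalkene, which has no γ-hydrogen and cannot deconjugate.

Step 9
Reactants: 16 (1E,7Z)-8-(tert-butyldimethylsilyloxy)-3,3,7,9-tetramethyl-1-nitrodeca-1,7,9-triene
Product: 17 (5S,6S,10S)-9-(tert-butyldimethylsilyloxy)-6α-nitro-11-nordrim-8-ene (trans-decalin, 5α-H, 10β-CH3, C8=C9 silyl enol ether)
Conditions: N,N'-(trans-cyclohexane-1,2-diyl)bis{N'-[3,5-bis(trifluoromethyl)phenyl]thiourea} (20 mol %, enantiomer chosen for the configuration of 17), 4 Å molecular sieves, toluene (0.02 M), 45 °C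
Reagents that add atoms: none
Why: Proposed new method: the two thiourea units bind the nitro oxygens through N–H···O hydrogen bonds and lower the LUMO of the E nitroalkene, which then takes up the electron-rich 2-silyloxydiene in a concerted but strongly asynchronous normal-demand [4+2] cycloaddition in which the nucleophilic enol ether carbon C10 bonds to the electrophilic C5 ahead of C7 to C6 (the matched, para orientation of OSi and NO2). The closest known reaction types are the thermal type 1 intramolecular Diels–Alder reaction of nitroalkene-terminated 1,7,9-decatrienes to trans-decalins and the thiourea-catalysed conjugate additions and cycloadditions of nitroalkenes; what is new is catalyst control of an intramolecular case with a fully substituted diene terminus. Ring B closes as the cyclohexene of the cycloaddition (bonds C5–C10 and C6–C7, new C8=C9 enol ether), and ring A closes in the same event as a six-membered carbocycle because the four-carbon C1–C4 tether, folded as a chair, joins the diene terminus C10 to the dienophile carbon C5. C10 and C5 are set relative to each other by the Z enol ether (tether outside, methyl inside) reacting through the nitro-endo, tether-exo transition state, which puts 10-CH3 and 5-H anti (trans fusion); C6 follows from suprafacial addition to the E alkene, which keeps NO2 trans to C4 and hence equatorial (6α); the absolute configuration of all three rests on the chiral pocket of the bound catalyst, which must shield one of the two enantiotopic face pairs of the achiral triene. The step needs endo over exo selectivity and a catalysed rate well above the racemic background: the gem-dimethyl group on C4 populates the reactive rotamer and disfavours a boat-like exo tether, the defined alkene geometries leave a single low-energy chair, and the crowding at C5 and C10 keeps the uncatalysed reaction slow at 45 °C.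

Step 10
Reactants: 17 9-(tert-butyldimethylsilyloxy)-6α-nitro-11-nordrim-8-ene
Product: 18 8α-methyl 6α-nitro-11-nordriman-9-one (5α-H, 10β-CH3)
Conditions: n-Bu4NF, AcOH, THF, 0 °C; then K2CO3 (cat.), MeOH, rt
Reagents that add atoms: none
Why: Fluoride cleavage of the silyl enol ether and protonation, followed by base equilibration through the enolate, which places the C8 methyl equatorial (8α) because the axial 8β position is 1,3-diaxial to the C10 methyl; the equatorial 6α-nitro group is likewise the thermodynamic epimer.

Step 11
Reactants: 18 8α-methyl 6α-nitro-11-nordriman-9-one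
Product: 20 8α-methyl 11-nordrimane-6,9-dione, via sodium nitronate 19 (not isolated)
Conditions: NaOMe, MeOH, rt; then aq. TiCl3 (4.5 equiv), rt
Reagents that add atoms: water, O
Why: Reductive Nef reaction, in which trivalent titanium reduces the nitronate to the imine and water hydrolyses it, the classical passage from a γ-nitro ketone to a 1,4-diketone; C5 and C8 keep the trans-fused, equatorial arrangement, which is also the thermodynamic one.

Step 12
Reactants: 20 8α-methyl 11-nordrimane-6,9-dione
Product: 21 6β-hydroxy-8α-methyl-11-nordriman-9-one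
Conditions: LiBH(s-Bu)3 (1.05 equiv), THF, −78 °C; H2O
Reagents that add atoms: none
Why: Chemo- and diastereoselective ketone reduction by a bulky borohydride: the β face of C6 is closed by the axial methyls on C4 and C10, so hydride enters equatorially from α and gives the axial 6β-alcohol, whereas C9, flanked by a quaternary and a tertiary carbon with its equatorial approach blocked by the C10 methyl, should stay untouched.

Step 13
Reactants: 21 6β-hydroxy-8α-methyl-11-nordriman-9-one
Product: 22 8α-methyl drim-9(11)-en-6β-ol (exocyclic C9=C11H2)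
Conditions: Ph3PCH3Br, KOt-Bu (each in excess), toluene, 100 °C
Reagents that add atoms: methyltriphenylphosphonium bromide, C[P+](c1ccccc1)(c1ccccc1)c1ccccc1.[Br-]
Why: Wittig methylenation under the forcing conditions used for hindered, enolisable ketones; the alkoxide is tolerated, and enolisation can only return the equatorial 8α-methyl ketone.

Step 14
Reactants: 22 8α-methyl drim-9(11)-en-6β-ol
Product: 23 9α,11-epoxy-8α-methyl driman-6β-ol
Conditions: 3-chloroperbenzoic acid, CH2Cl2, 0 °C
Reagents that add atoms: 3-chloroperbenzoic acid, OOC(=O)c1cccc(Cl)c1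
Why: Prilezhaev epoxidation; the peracid reaches the 1,1-disubstituted alkene from the α face, anti to the axial C10 methyl, which sets C9 with oxygen α (axial) and C11 β (equatorial).

Step 15
Reactants: 23 9α,11-epoxy-8α-methyl driman-6β-ol; 24 2-methylprop-2-en-1-ol (methallyl alcohol)
Product: 26 15-norlabd-13(16)-ene-6β,9α,14-triol, via dilithiated methallyl alcohol 25 (not isolated)
Conditions: 24, n-BuLi (2 equiv per 24), N,N,N',N'-tetramethylethylenediamine, Et2O, 0 °C to rt; then 23, THF, 0 to 40 °C; H2O
Reagents that add atoms: none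
Why: SN2 opening of a 2,2-disubstituted epoxide at its CH2 terminus (C11–C12 bond) by an allyllithium, the most reactive carbon nucleophile type for hindered spiro-epoxides; the C9–O bond is not touched, so the 9α configuration is kept.

Step 16
Reactants: 26 15-norlabd-13(16)-ene-6β,9α,14-triol
Product: 27 (13R)-13,16-epoxy-15-norlabdane-6β,9α,14-triol
Conditions: Ti(Oi-Pr)4, D-(−)-diisopropyl tartrate, t-BuOOH, 4 Å molecular sieves, CH2Cl2, −20 °C
Reagents that add atoms: tert-butyl hydroperoxide, CC(C)(C)OO
Why: Sharpless asymmetric epoxidation of a 2-substituted allylic alcohol; with the D-(−)-tartrate, oxygen is delivered under reagent control to the face that gives the (13R)-epoxide, the decalin centres being too remote to interfere.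

Step 17
Reactants: 27 (13R)-13,16-epoxy-15-norlabdane-6β,9α,14-triol
Product: 28 (13S)-13,16-epoxy-6β,9α-dihydroxy-15-norlabdan-14-al
Conditions: 2,2,6,6-tetramethylpiperidin-1-oxyl (10 mol %), PhI(OAc)2, CH2Cl2, 0 °C to rt
Reagents that add atoms: none
Why: Oxoammonium oxidation, selective for the primary alcohol over the hindered axial 6β-hydroxyl and the tertiary 9α-hydroxyl and routinely applied to 2,3-epoxy alcohols; C13 bears no hydrogen and cannot epimerise (only the descriptor changes).

Step 18
Reactants: 28 (13S)-13,16-epoxy-6β,9α-dihydroxy-15-norlabdan-14-al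
Product: 29 (13R)-13,16-epoxylabd-14-yne-6β,9α-diol
Conditions: dimethyl (1-diazo-2-oxopropyl)phosphonate, K2CO3, MeOH, 0 °C to rt
Reagents that add atoms: dimethyl (1-diazo-2-oxopropyl)phosphonate, COP(=O)(OC)C(=[N+]=[N-])C(C)=O
Why: The Ohira–Bestmann variant of the Seyferth–Gilbert homologation converts the non-enolisable aldehyde into the terminal alkyne (C14≡C15) under carbonate conditions that leave the epoxide intact.

Step 19
Reactants: 29 (13R)-13,16-epoxylabd-14-yne-6β,9α-diol
Product: 30 (13S)-9α,13-epoxylabd-14-yne-6β,16-diol
Conditions: camphor-10-sulfonic acid (10 mol %), CH2Cl2, 0 °C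
Reagents that add atoms: none
Why: Acid-catalysed 5-exo-tet epoxide opening; the 9α-hydroxyl attacks the tertiary, propargylic C13 opposite the epoxide oxygen, so ring C closes with inversion ((13R)-epoxide to (13S)-ether) and C16 is released as CH2OH.

Step 20
Reactants: 30 (13S)-9α,13-epoxylabd-14-yne-6β,16-diol
Product: 31 (13S)-9α,13:15,16-diepoxylabd-14-en-6β-ol
Conditions: Mo(CO)6 (25 mol %), Et3N, Et2O, hν (350 nm), rt; chromatography on basic alumina
Reagents that add atoms: none
Why: Endo-selective alkynol cycloisomerisation, in which a zerovalent molybdenum carbonyl–amine complex turns the terminal alkyne into a vinylidene that the C16 hydroxyl traps at C15, the established way from 1-alkyn-4-ols to 2,3-dihydrofurans; the basic medium protects the acid-labile spiro enol ether.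

Step 21
Reactants: 31 (13S)-9α,13:15,16-diepoxylabd-14-en-6β-ol
Product: 32 (13S)-6β-acetoxy-9α,13:15,16-diepoxylabd-14-ene (target, 5S,6R,8R,9R,10S,13S)
Conditions: Ac2O, 4-(dimethylamino)pyridine, Et3N, CH2Cl2, 40 °C
Reagents that add atoms: acetic anhydride, CC(=O)OC(C)=O
Why: Nucleophile-catalysed acylation of the only remaining hydroxyl; the basic medium avoids acid-induced opening of ring C to the furan, and warming offsets the 1,3-diaxial hindrance at 6β.

**Compound list**
1 | methyl isobutyrate | COC(=O)C(C)C | starting material
2 | 1,2-dibromoethane | BrCCBr | starting material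
3 | lithium enolate of methyl isobutyrate | COC(O[Li])=C(C)C | intermediate
4 | methyl 4-bromo-2,2-dimethylbutanoate | COC(=O)C(C)(C)CCBr | intermediate
5 | methyl 4-iodo-2,2-dimethylbutanoate | COC(=O)C(C)(C)CCI | intermediate
6 | methacrolein | CC(=C)C=O | starting material
7 | isopropenylmagnesium bromide | CC(=C)[Mg]Br | starting material
8 | 2,4-dimethylpenta-1,4-dien-3-ol | CC(=C)C(O)C(C)=C | intermediate
9 | tert-butyl[(2,4-dimethylpenta-1,4-dien-3-yl)oxy]dimethylsilane | CC(=C)C(O[Si](C)(C)C(C)(C)C)C(C)=C | intermediate
10 | 3-(tert-butyldimethylsilyloxy)-2,4-dimethylpentadienyllithium | [Li]C/C(C)=C(\O[Si](C)(C)C(C)(C)C)C(C)=C | intermediate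
11 | methyl (6Z)-7-(tert-butyldimethylsilyloxy)-2,2,6,8-tetramethylnona-6,8-dienoate | COC(=O)C(C)(C)CCC/C(C)=C(\O[Si](C)(C)C(C)(C)C)C(C)=C | intermediate
12 | (6Z)-7-(tert-butyldimethylsilyloxy)-2,2,6,8-tetramethylnona-6,8-dienal | O=CC(C)(C)CCC/C(C)=C(\O[Si](C)(C)C(C)(C)C)C(C)=C | intermediate
13 | nitromethane | C[N+](=O)[O-] | starting material
14 | (7Z)-8-(tert-butyldimethylsilyloxy)-3,3,7,9-tetramethyl-1-nitrodeca-7,9-dien-2-ol (racemic) | [O-][N+](=O)CC(O)C(C)(C)CCC/C(C)=C(\O[Si](C)(C)C(C)(C)C)C(C)=C | intermediate
15 | methanesulfonate of 14 | [O-][N+](=O)CC(OS(C)(=O)=O)C(C)(C)CCC/C(C)=C(\O[Si](C)(C)C(C)(C)C)C(C)=C | intermediate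
16 | (1E,7Z)-8-(tert-butyldimethylsilyloxy)-3,3,7,9-tetramethyl-1-nitrodeca-1,7,9-triene | [O-][N+](=O)/C=C/C(C)(C)CCC/C(C)=C(\O[Si](C)(C)C(C)(C)C)C(C)=C | intermediate
17 | (5S,6S,10S)-9-(tert-butyldimethylsilyloxy)-6α-nitro-11-nordrim-8-ene | [O-][N+](=O)[C@H]1CC(C)=C(O[Si](C)(C)C(C)(C)C)[C@@]2(C)CCCC(C)(C)[C@H]12 | intermediate
18 | 8α-methyl 6α-nitro-11-nordriman-9-one | [O-][N+](=O)[C@H]1C[C@@H](C)C(=O)[C@@]2(C)CCCC(C)(C)[C@H]12 | intermediate
19 | sodium nitronate of 18 | [Na+].[O-][N+]([O-])=C1C[C@@H](C)C(=O)[C@@]2(C)CCCC(C)(C)[C@H]12 | intermediate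
20 | 8α-methyl 11-nordrimane-6,9-dione | O=C1C[C@@H](C)C(=O)[C@@]2(C)CCCC(C)(C)[C@H]12 | intermediate
21 | 6β-hydroxy-8α-methyl-11-nordriman-9-one | O[C@@H]1C[C@@H](C)C(=O)[C@@]2(C)CCCC(C)(C)[C@H]12 | intermediate
22 | 8α-methyl drim-9(11)-en-6β-ol | O[C@@H]1C[C@@H](C)C(=C)[C@@]2(C)CCCC(C)(C)[C@H]12 | intermediate
23 | 9α,11-epoxy-8α-methyl driman-6β-ol | O[C@@H]1C[C@@H](C)[C@]2(CO2)[C@@]2(C)CCCC(C)(C)[C@H]12 | intermediate
24 | 2-methylprop-2-en-1-ol | CC(=C)CO | starting material
25 | C,O-dilithiated 2-methylprop-2-en-1-ol | [Li]CC(=C)CO[Li] | intermediate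
26 | 15-norlabd-13(16)-ene-6β,9α,14-triol | O[C@@H]1C[C@@H](C)[C@](O)(CCC(=C)CO)[C@@]2(C)CCCC(C)(C)[C@H]12 | intermediate
27 | (13R)-13,16-epoxy-15-norlabdane-6β,9α,14-triol | O[C@@H]1C[C@@H](C)[C@](O)(CC[C@@]3(CO)CO3)[C@@]2(C)CCCC(C)(C)[C@H]12 | intermediate
28 | (13S)-13,16-epoxy-6β,9α-dihydroxy-15-norlabdan-14-al | O[C@@H]1C[C@@H](C)[C@](O)(CC[C@@]3(C=O)CO3)[C@@]2(C)CCCC(C)(C)[C@H]12 | intermediate
29 | (13R)-13,16-epoxylabd-14-yne-6β,9α-diol | O[C@@H]1C[C@@H](C)[C@](O)(CC[C@@]3(C#C)CO3)[C@@]2(C)CCCC(C)(C)[C@H]12 | intermediate
30 | (13S)-9α,13-epoxylabd-14-yne-6β,16-diol | O[C@@H]1C[C@@H](C)[C@]2(CC[C@](C#C)(CO)O2)[C@@]2(C)CCCC(C)(C)[C@H]12 | intermediate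
31 | (13S)-9α,13:15,16-diepoxylabd-14-en-6β-ol | O[C@@H]1C[C@@H](C)[C@]2(CC[C@@]3(C=COC3)O2)[C@@]2(C)CCCC(C)(C)[C@H]12 | intermediate
32 | (13S)-6β-acetoxy-9α,13:15,16-diepoxylabd-14-ene | CC(=O)O[C@@H]1C[C@@H](C)[C@]2(CC[C@@]3(C=COC3)O2)[C@@]2(C)CCCC(C)(C)[C@H]12 | target

Total step count: 21
Longest linear sequence: 19 steps (6 to 32, steps 3 to 21)

**Steps most likely to fail**

1. Step 9. The hydrogen-bond donor may accelerate the reaction too little over the racemic background. It may also fail to tell the two enantiotopic face pairs apart, or the crowded C5–C10 bond may form only at temperatures where catalyst binding is lost.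
   - The fallback uses known chemistry and sets out from 16. Uncatalysed thermal intramolecular Diels–Alder reaction (toluene, 120 °C, sealed tube, 2,6-di-tert-butyl-4-methylphenol) should give the racemic trans-fused adduct F1.
   - Desilylation and equilibration as in step 10 give the racemic nitro ketone F2.
   - F2 is resolved by preparative chromatography on a cellulose tris(3,5-dimethylphenylcarbamate) phase. The (5S,6S,8R,10S) enantiomer is 18, where the route is rejoined.

2. Step 5. The two methyl groups may push the pentadienyl anion into a U shape, which erodes the Z geometry. Alkylation at the central carbon, silyl migration to carbon or attack on the ester may also compete.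
   - The fallback builds the ketone first and sets out from 1. Enolate 3 is alkylated with 1,3-dibromopropane to methyl 5-bromo-2,2-dimethylpentanoate F3.
   - The lithium enolate of methyl propanoate (THF/DMPU) is alkylated with F3 to give dimethyl 2,2,6-trimethylheptanedioate F4.
   - MeNH(OMe)·HCl with i-PrMgCl converts only the less hindered ester into the Weinreb amide F5.
   - Grignard reagent 7 turns F5 into the enone ester F6.
   - Soft enolisation (t-BuMe2SiOSO2CF3, Et3N, CH2Cl2) gives 11 together with its (6E)-isomer F7.
   - F7 is separated on Et3N-deactivated silica and returned to F6 with n-Bu4NF/AcOH. The route is rejoined at 11.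

3. Step 15. Substitution at the neopentyl-like C11 may be too slow, so the strongly basic dilithio reagent removes H-8 and isomerises the epoxide instead.
   - The fallback replaces the polar substitution by a radical C–C bond formation and sets out from 23. MgI2 (Et2O, −40 °C) opens the epoxide to the 11-iodo-6β,9α-diol F8.
   - Keck-type radical allylation with ethyl 2-[(tributylstannyl)methyl]acrylate and 2,2'-azobis(2-methylpropionitrile) in benzene at 80 °C is insensitive to the neopentyl environment. It should give the ethyl acrylate F9.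
   - i-Bu2AlH (CH2Cl2, −78 °C) reduces F9 to 26, where the route is rejoined.

**Further compounds**
F1 | step 9 | racemic 9-(tert-butyldimethylsilyloxy)-6α-nitro-11-nordrim-8-ene (17 plus mirror image) | [O-][N+](=O)[C@H]1CC(C)=C(O[Si](C)(C)C(C)(C)C)[C@@]2(C)CCCC(C)(C)[C@H]12.[O-][N+](=O)[C@@H]1CC(C)=C(O[Si](C)(C)C(C)(C)C)[C@]2(C)CCCC(C)(C)[C@@H]12
F2 | step 9 | racemic 8α-methyl 6α-nitro-11-nordriman-9-one (18 plus mirror image) | [O-][N+](=O)[C@H]1C[C@@H](C)C(=O)[C@@]2(C)CCCC(C)(C)[C@H]12.[O-][N+](=O)[C@@H]1C[C@H](C)C(=O)[C@]2(C)CCCC(C)(C)[C@@H]12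
F3 | step 5 | methyl 5-bromo-2,2-dimethylpentanoate | COC(=O)C(C)(C)CCCBr
F4 | step 5 | dimethyl 2,2,6-trimethylheptanedioate (racemic) | COC(=O)C(C)CCCC(C)(C)C(=O)OC
F5 | step 5 | methyl 7-[methoxy(methyl)amino]-2,2,6-trimethyl-7-oxoheptanoate (racemic) | CON(C)C(=O)C(C)CCCC(C)(C)C(=O)OC
F6 | step 5 | methyl 2,2,6,8-tetramethyl-7-oxonon-8-enoate (racemic) | COC(=O)C(C)(C)CCCC(C)C(=O)C(C)=C
F7 | step 5 | methyl (6E)-7-(tert-butyldimethylsilyloxy)-2,2,6,8-tetramethylnona-6,8-dienoate | COC(=O)C(C)(C)CCC/C(C)=C(/O[Si](C)(C)C(C)(C)C)C(C)=C
F8 | step 15 | 11-iodo-8α-methyl drimane-6β,9α-diol | O[C@@H]1C[C@@H](C)[C@](O)(CI)[C@@]2(C)CCCC(C)(C)[C@H]12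
F9 | step 15 | ethyl 6β,9α-dihydroxy-15-norlabd-13(16)-en-14-oate | O[C@@H]1C[C@@H](C)[C@](O)(CCC(=C)C(=O)OCC)[C@@]2(C)CCCC(C)(C)[C@H]12
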